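Start from a small charge: the first nucleophile stands at 1.20 equiv to the substrate, and the plateau is to be read against that amount.

| flask | substrate | first nucleophile | second nucleophile | capture agent | temperature | remark | time |
|---|---|---|---|---|---|---|---|
| grey | 0.050 M | 1.2 equiv | 1.8 equiv | 5 mM | 110 °C | the very flask that is asked about, followed so far |  |
| green | 0.050 M | 1.2 equiv | 2.7 equiv | 5 mM | 105 °C | run made earlier |  |
| flask | 0.050 M | 1.20 equiv | 1.80 equiv | 5.00 mM | 110 °C |  | 80 min |

| grey: time / min | grey: target / % | green: time / min | green: target / % |
|---|---|---|---|
| 6.00 | 67.2 | 0.417 | 11.8 |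
| 10.0 | 68.0 | 1.33 | 33.1 |
| 20.0 | 67.5 | 2.00 | 46.3 |
| 30.0 | 67.5 | 3.00 | 59.1 |
| 50.0 | 67.7 | 5.00 | 65.4 |
| 80.0 | 67.7 | 6.00 | 65.8 |

(readings scatter by 0.3 percentage points)

- Wednesday's: at 80 min add second nucleophile, 50.0% of the amount charged, then wait 80 min
- Sunday's: at 80 min take out 90% of the target then present, then wait 80 min
- Saturday's: at 80 min raise the temperature by 10 K, then wait 80 min
- Monday's: change nothing and wait 80 min more

* target, in percent of the substrate first charged, at 80 min
* the remedy with the largest gain of target, or "none" below 2 percentage points (Wednesday's / Sunday's / Saturday's / Monday's / none)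
* target present, with what was taken out counted in, in percent of the substrate first charged, after Sunday's
* target present, with what was taken out counted in, in percent of the substrate first charged, after Saturday's

- target taken out counts as made
- the earlier runs were read with a standard deviation of 0.3 percentage points
- additions bring no volume worth counting

Climb the ladder of times from the fastest rung. In the green run, treat one minus the target fraction as a decaying signal: it gives 0.301 min⁻¹ at 0.417 min and 0.298 min⁻¹ at 3.00 min, so the green readings climb with a time constant of about 3.36 min.

On the next rung that growth stops in the green run. The same exponential predicts 83.3% at 6.00 min, but the reading is 65.8%, a level the exponential reaches at about 3.60 min.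

On the slowest rung, the grey flask stays flat up to 80.0 min. Replace its curve by its mean, 67.6%, and check the error: the reading at 10.0 min lies 0.4 percentage points away, against a scatter of 0.3 points.

Now assume, as my own reckoning, that first nucleophile is the limiting reagent. Assume also that each target takes one first nucleophile. Define the waste ratio, the first nucleophile that missed target per unit of target made, both as fractions of the substrate charge: 0.775. Wednesday's adds second nucleophile and the other remedies add nothing, so on this assumption I expect the mean at 80 min, and no remedy above 2 points.

The forecast gives 67.6%, best none, 67.7% after Sunday's and 67.6% after Saturday's, reasoning that “The yield therefore looks fixed by partition or a limiting reagent”.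

The simulation gives 67.5%, best none, 67.5% and 67.5%, so the forecast stands.

    substrate ⇌ open intermediate (K = 0.0580, k = 0.00772 s⁻¹, Ea = 93.0 kJ mol⁻¹, ΔH = −16.0 kJ mol⁻¹)
    first nucleophile + open intermediate → target (k = 521 M⁻¹ s⁻¹, Ea = 43.0 kJ mol⁻¹)
    second nucleophile + open intermediate → other capture product (k = 43.7 M⁻¹ s⁻¹, Ea = 54.0 kJ mol⁻¹)
    2 first nucleophile → homo dimer (k = 0.155 M⁻¹ s⁻¹, Ea = 71.0 kJ mol⁻¹)
    open intermediate + capture agent → trapped intermediate (k = 0.0621 M⁻¹ s⁻¹, Ea = 51.0 kJ mol⁻¹)
    second nucleophile → decomposed reagent (k = 0.167 s⁻¹, Ea = 97.0 kJ mol⁻¹)
    (constants at 110 °C)

In this flask, half of the target step's turnover is done by 0.918 min, far earlier than 80 min. At 8.00 min first nucleophile already stands at 0%, with substrate still at 30.0%. The waste ratio, taken as two first nucleophile per homo dimer, implies 0.0131 M of homo dimer; the flask holds 0.0131 M.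

The homo dimer step goes with the square of first nucleophile. Assume that the growth of target keeps the pace of the substrate whatever the charge of first nucleophile, take a mean amount of first nucleophile proportional to its charge, and so scale the ratio by the square of the charge. For the neighbour with 0.720 equiv, this gives 0.279 and target 56.3%; the computed result is 53.6%.

(The earlier runs and the new flask are simulated on assumed constants.)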